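**Remark:** positions are given in germacranolide numbering of the target (C1=C10 carries C14, C4=C5 carries C15, the lactone oxygen is on C6, C11–C13 belong to the lactone); TBS = tert-butyldimethylsilyl, TBDPS = tert-butyldiphenylsilyl, TES = triethylsilyl; compound 20 is an enol/aldehyde tautomer pair written as its hydrogen-bonded enol.

## Analysis of the target

The target 35 is a cis,cis-germacranolide: a cyclodeca-1(10),4-diene fused trans across C6–C7 to an α-methylene-γ-butyrolactone (O on C6, C11=C13, C12=O) and acylated on O8 by (S)-2-methylbutanoic acid. Both ring alkenes are trisubstituted with their ring bonds cis (E by the sequence rule); C1=C10 carries the C14 aldehyde and C4=C5 the C15 carbinol. C6, C7 and C8 are contiguous and all R; read as an open chain, C6/C7 are syn and C7/C8 anti in the aldol sense, and the fourth stereocentre lies in the acyl group, α to an ester. The α-methylene lactone and the enal are Michael acceptors, so strong bases, hydrides and nucleophiles must all be used before the end. A free 8-OH would add to a C14 aldehyde as a five-membered hemiacetal and can also take over the lactone acyl group, so O8 has to be acylated before C14 reaches the aldehyde level. The difficulty is the ten-membered ring with two Z-type trisubstituted alkenes, together with telling apart C14 and C15 (same kind of carbon, different oxidation level) and the two carboxyl carbons C12 and C14. The strategy rests on the C1–C2 bond: C2 belongs to the only heteroatom-free CH2–CH2 bridge, and C1 is the β-carbon of the C14-conjugated alkene, which an enol triflate of an α-formyl ester presents as an electrophile.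

## Retrosynthetic reasoning

**35 back to 31 and 32.** The last operations are removal of the C15 silyl group (34), oxidation at C14 (33 to 34) and acylation of O8 with acid 32 (31 to 33). The ester is introduced after all hydride and enolate chemistry because its α-centre is epimerisable. It is introduced before C14 becomes an aldehyde, so that no γ-hydroxy aldehyde is ever present. In 33 C14 is a primary triethylsilyl ether that can be oxidised directly while the C15 TBDPS ether stays.

**31 back to 23.** The exocyclic C11=C13 bond is cut back to the lactone enolate of 25 and iminium salt 26. The C14 alcohol of 25 comes from the conjugated ester of 23. For that reduction the lactone is masked in the flask as silyl ketene acetal 24, so the lactone is never reduced and nothing has to be re-oxidised. The reduction precedes the methylenation because afterwards the lactone would have no α-hydrogen left for masking.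

**23 back to 21 (key disconnection, C1–C2).** The sp3–sp2 bond C1–C2 is cut. C2 becomes the boron-bearing carbon of alkylborane 22, obtained by hydroboration of the terminal C2=C3 alkene of the diene in 21. C1 becomes the enol triflate carbon of 21. The cut is made here because it creates no stereocentre, uses the C1=C10 geometry already fixed in 21, and leaves C6, C7 and C8 to be set in open-chain intermediates. The forward reaction must close a ten-membered ring against intermolecular coupling.

**21 back to 17 and 18.** The enol triflate is the O-sulfonylated enolate of formyl ester 20, and C1 comes from ethyl formate 18 by Claisen condensation at C10 of 17. The lactone α-CH2 (C11) of 17 is more acidic than C10, so a direct formylation would go to the wrong carbon. The lactone is therefore first converted in the flask into silyl ketene acetal 19, which leaves C10 as the only enolisable position.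

**17 back to 12 and 13.** The C8 carbinol of 16 (silylated in 17) is traced to ketone 15, whose reduction anti to the C7–C6 bond gives the 7,8-anti relationship. The C8–C9 bond of 15 is cut to thioester 12 and zinc homoenolate 14, made from iodo ester 13. This brings in C9, C10 and C14 in one piece and at the ester level.

**12 back to 9 and 6.** The C6–C7 bond and the lactone C–O bond are cut together. A syn-aldol of imide 9 with dienal 6 gives adduct 10 with C6 and C7 set by the auxiliary, and 10 lactonises to the trans-lactone 11. An anti-aldol across C7–C8 followed by alkenylation of a C6 aldehyde was also considered. It was set aside because it needs an anti-selective aldol with an enolisable aldehyde, substrate-controlled addition at C6, and a C5-metalated diene that is hard to make with the right geometry.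

**6 back to 1 and 4; 9 back to 7 and 8.** The cis relationship of C6 and C3 on C4=C5 is traced to vinyl iodide 3, made by hydroxyl-directed trans-hydroalumination and iodinolysis of alkynol 2 (from diol 1). The vinyl group C3=C2 comes from stannane 4 with retention. Imide 9 is the N-acylation product of oxazolidinone 7 and acid chloride 8.

## Alternatives that were turned down

**Alternative 1:** The ring is cut at C5–C6 together with the lactone C–O bond. In the forward sense CrCl2 with catalytic NiCl2 would join an alkenyl iodide at C5 to an aldehyde at C6, and the resulting alkoxide would lactonise onto a C12 methyl ester to give A1.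
- In favour: this coupling is the best-precedented way to close ten-membered carbocycles and tolerates esters and silyl ethers. It makes the lactone in the same operation. C14 is already at the alcohol level as a p-methoxybenzyl ether, so no ester has to be reduced late.
- Against: C6 is created during ring closure, so its configuration depends on the conformation of the forming ring and not on a reagent. The aldehyde is α-branched and β-silyloxy, hence prone to epimerisation and elimination. Both trisubstituted ring alkenes must be built in the open chain without an enolate handle at C10.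
- Comparison: Alternative 1 is stronger on precedent for the ring closure and on the oxidation level of C14. The chosen route sets every stereocentre before cyclisation and closes the ring at a bond where no stereocentre forms.

**Alternative 2:** The C2–C3 bond is traced back through a [3,3] shift to a six-membered ring in which C5 and C10 are still bonded. KH with 18-crown-6 would form the alkoxide, the oxy-Cope shift would open the ten-membered ring, and N-phenylbis(trifluoromethanesulfonimide) would trap the C10 enolate as enol triflate A2.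
- In favour: the ring forms unimolecularly, without dilution or metal. The isopropenyl-type side chain on C7 already contains C11=C13, so no methylenation is needed.
- Against: both ring alkenes are formed in the rearrangement, and their geometry is set by the transition state. In A2 the triflate oxygen is cis to C2, so the carbon that later replaces it would end on the wrong side of C1=C10 for 35, and a geometric inversion would be needed. C14 still has to be added by carbonylation. The substituted cyclohexanol with three stereocentres and a tertiary carbinol is a long synthesis in itself.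
- Comparison: Alternative 2 is stronger on the efficiency of ring formation. The chosen route fixes the C1=C10 geometry by enolate trapping in an open chain and carries C14 from the start.

**Alternative 3:** The ring is cut at C7–C8. CrCl2 (divalent chromium) would turn a C13 allylic bromide on a butenolide into an allylchromium species that adds through C7 to a C8 aldehyde, restoring the C11=C13 methylene and giving A3.
- In favour: one step closes the ring, makes C7–C8, sets two stereocentres and delivers the finished α-methylene lactone with a free 8-OH. The endgame is then the shortest of all (acylation, ether cleavage, oxidation, desilylation).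
- Against: C7 and C8 are both created in the macrocyclisation. Addition anti to the C6 substituent is likely, but the C7/C8 relationship depends on how the aldehyde sits in a cyclic transition state inside a forming ten-membered ring. The C6 hydrogen of the butenolide is allylic twice over and easily lost. The allylic bromide is a sensitive alkylating agent to carry next to two trisubstituted alkenes.
- Comparison: Alternative 3 is stronger on convergence and on step count after cyclisation. The chosen route offers stereocentres set one at a time by an auxiliary and by Felkin control, each checkable before the ring is closed.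

Key step: step 13

## Route

Step 1
Reactants: 1 but-2-yne-1,4-diol
Product: 2 4-(TBDPSO)but-2-yn-1-ol
Conditions: 1 (3 equiv), imidazole, TBDPSCl (1 equiv), DMF, 0 °C → rt
Reagents that add atoms: tert-butyl(chloro)diphenylsilane, CC(C)(C)[Si](Cl)(c1ccccc1)c1ccccc1
Why: Statistical monosilylation of a cheap symmetric diol used in excess; diol and bis-ether are removed by polarity.

Step 2
Reactants: 2 monosilylated butynediol
Product: 3 (2Z)-4-(TBDPSO)-3-iodobut-2-en-1-ol
Conditions: NaAlH2(OCH2CH2OMe)2 (1.5 equiv), THF, 0 °C → rt; EtOAc, 0 °C; I2, THF, −78 → 0 °C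
Reagents that add atoms: iodine, II
Why: Hydroxyl-directed trans-hydroalumination places aluminium on the distal alkyne carbon (future C4) in a five-membered alkoxyaluminate and hydride on C5 from the opposite face; iodinolysis with retention should give the iodide cis to the CH2OH carbon (future C6).

Step 3
Reactants: 3 Z-iodo allylic alcohol; 4 tributyl(ethenyl)stannane
Product: 5 (2E)-3-[(TBDPSO)methyl]penta-2,4-dien-1-ol
Conditions: Pd(PPh3)4 (5 mol %), CuI (10 mol %), DMF, rt → 40 °C
Reagents that add atoms: none
Why: Stille coupling goes with retention at the alkenyl iodide, so the vinyl group (C3=C2) ends cis to C6 on C4=C5, the ring-cis geometry of the target.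

Step 4
Reactants: 5 dienol
Product: 6 (2E)-3-[(TBDPSO)methyl]penta-2,4-dienal
Conditions: MnO2 (activated, excess), CH2Cl2, rt, dark; filtered and used at once
Reagents that add atoms: none
Why: Allylic oxidation on neutral MnO2 avoids the acid or base that could isomerise the β,β-disubstituted enal about C4=C5.

Step 5
Reactants: 7 (4S)-4-benzyl-1,3-oxazolidin-2-one; 8 methyl 4-chloro-4-oxobutanoate
Product: 9 methyl 4-[(4S)-4-benzyl-2-oxo-1,3-oxazolidin-3-yl]-4-oxobutanoate
Conditions: n-BuLi, THF, −78 °C; then 8, −78 → 0 °C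
Reagents that add atoms: none
Why: N-acylation of the lithiated oxazolidinone by the acid chloride (Evans imide formation).

Step 6
Reactants: 9 succinate imide; 6 dienal
Product: 11 (4S)-4-benzyl-3-{[(2R,3S)-2-{(1E)-2-[(TBDPSO)methyl]buta-1,3-dien-1-yl}-5-oxooxolan-3-yl]carbonyl}-1,3-oxazolidin-2-one, via aldol adduct 10 (not isolated)
Conditions: n-Bu2BOTf, i-Pr2NEt, CH2Cl2, −78 → 0 °C; 6, −78 → 0 °C; pH 7 buffer, MeOH, H2O2, 0 °C; then pyridinium p-toluenesulfonate (cat.), CH2Cl2, rt
Reagents that add atoms: none
Why: Evans syn-aldol: the Z boron enolate reacts through a Zimmerman–Traxler chair on the face away from the benzyl group, which sets C7 and C6 in the 6,7-syn relationship of the target. The C6 hydroxyl then closes onto the C12 methyl ester, and a syn adduct can only give the trans-disubstituted γ-lactone.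

Step 7
Reactants: 11 lactone imide
Product: 12 S-ethyl (2R,3S)-2-{(1E)-2-[(TBDPSO)methyl]buta-1,3-dien-1-yl}-5-oxooxolane-3-carbothioate
Conditions: EtSH, n-BuLi (LiSEt), THF, 0 °C
Reagents that add atoms: ethanethiol, CCS
Why: Thiolate transacylation attacks the exocyclic imide carbonyl and releases the auxiliary 7 for recovery; the weakly basic thiolate should leave C7 and the β-acyloxy arrangement intact.

Step 8
Reactants: 12 thioester; 13 methyl 3-iodopropanoate
Product: 15 methyl 4-[(2R,3S)-2-{(1E)-2-[(TBDPSO)methyl]buta-1,3-dien-1-yl}-5-oxooxolan-3-yl]-4-oxobutanoate, via zinc homoenolate 14 (not isolated)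
Conditions: 13, Zn (activated with BrCH2CH2Br and Me3SiCl), THF, 35 °C; then 12, PdCl2(PPh3)2 (5 mol %), toluene, rt
Reagents that add atoms: none
Why: Fukuyama coupling: palladium-catalysed acylation of the alkylzinc iodide by the thioester forms C8–C9 under neutral conditions, which the methyl ester, the lactone and the base-sensitive β-acyloxy ketone should tolerate.

Step 9
Reactants: 15 keto ester
Product: 16 methyl (4R)-4-hydroxy-4-[(2R,3R)-2-{(1E)-2-[(TBDPSO)methyl]buta-1,3-dien-1-yl}-5-oxooxolan-3-yl]butanoate
Conditions: LiBH(s-Bu)3, THF, −78 °C; AcOH quench at −78 °C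
Reagents that add atoms: none
Why: Felkin–Anh reduction: the bulky hydride should attack the C8 ketone anti to the C7–C6 bond, the larger and oxygen-bearing ring branch, giving the 8R alcohol (7,8-anti). Esters and lactone are not reduced at this temperature, and the cold acidic quench prevents lactonisation onto C14.

Step 10
Reactants: 16 hydroxy ester
Product: 17 methyl (4R)-4-(TBSO)-4-[(2R,3S)-2-{(1E)-2-[(TBDPSO)methyl]buta-1,3-dien-1-yl}-5-oxooxolan-3-yl]butanoate
Conditions: t-BuMe2SiOTf, 2,6-lutidine, CH2Cl2, −78 → 0 °C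
Reagents that add atoms: tert-butyldimethylsilyl trifluoromethanesulfonate, CC(C)(C)[Si](C)(C)OS(=O)(=O)C(F)(F)F
Why: Silylation of the hindered secondary alcohol, carried out directly on the crude alcohol so that the γ-hydroxy ester cannot lactonise and the lactone cannot migrate to O8.

Step 11
Reactants: 17 silyl ether; 18 ethyl formate
Product: 20 methyl (2Z,4R)-4-(TBSO)-2-(hydroxymethylidene)-4-[(2R,3S)-2-{(1E)-2-[(TBDPSO)methyl]buta-1,3-dien-1-yl}-5-oxooxolan-3-yl]butanoate, via silyl ketene acetal 19 (not isolated)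
Conditions: LiN(SiMe3)2 (1.0 equiv), THF, −78 °C, then Me3SiCl; LiN(i-Pr)2 (1.5 equiv), −78 °C; 18 (1.2 equiv), −78 → −40 °C; 1 M HCl work-up
Reagents that add atoms: none
Why: The lactone α-CH2 is the most acidic position and is first removed from play as its O-silyl ketene acetal. The stronger amide base then enolises only the C14 ester, and Claisen condensation with ethyl formate installs C1; acidic work-up returns the lactone.

Step 12
Reactants: 20 formyl ester
Product: 21 methyl (2E,4R)-4-(TBSO)-4-[(2R,3S)-2-{(1E)-2-[(TBDPSO)methyl]buta-1,3-dien-1-yl}-5-oxooxolan-3-yl]-2-({[(trifluoromethyl)sulfonyl]oxy}methylidene)butanoate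
Conditions: KN(SiMe3)2 (1.05 equiv), 18-crown-6, THF, −78 °C; N-(5-chloropyridin-2-yl)bis(trifluoromethanesulfonyl)imide, −78 → −20 °C
Reagents that add atoms: N-(5-chloropyridin-2-yl)-1,1,1-trifluoro-N-[(trifluoromethyl)sulfonyl]methanesulfonamide, FC(F)(F)S(=O)(=O)N(c1ccc(Cl)cn1)S(=O)(=O)C(F)(F)F
Why: O-sulfonylation of a β-dicarbonyl enolate. With the potassium ion held by the crown ether there is no chelate, so the enolate oxygen should lie anti to the ester carbonyl and the triflate should form cis to C9 (E), leaving hydrogen next to the ester. Only the far more acidic formyl ester is deprotonated.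

Step 13
Reactants: 21 enol triflate diene
Product: 23 methyl (3aS,4R,6E,10E,11aR)-4-(TBSO)-10-[(TBDPSO)methyl]-2-oxo-2,3,3a,4,5,8,9,11a-octahydrocyclodeca[b]furan-6-carboxylate, via alkylborane 22 (not isolated)
Conditions: 9-borabicyclo[3.3.1]nonane (1.3 equiv), THF, 0 °C → rt; then addition over ca. 10 h to Pd(PPh3)4 (20 mol %), K3PO4 (3 M aq., 3 equiv), 1,4-dioxane, 60 °C, degassed, final ca. 0.002 M
Reagents that add atoms: none
Why: The borane adds anti-Markovnikov to the monosubstituted C2=C3 alkene only, because the trisubstituted C4=C5 and the electron-poor enol triflate alkene react far more slowly and ester and lactone are inert at this temperature; this gives primary borane 22. Zerovalent palladium inserts into the C1–O bond of the activated β-triflyloxy enoate with retention, phosphate turns the borane into a borate that passes C2 to palladium, and reductive elimination forms C1–C2. The closest known reactions are intramolecular B-alkyl Suzuki–Miyaura macrocyclisations and intermolecular couplings of alkyl-9-BBN reagents with enol triflates of β-dicarbonyl compounds; a ten-membered ring is at the small end of what this cyclisation has closed. The carbocycle closes through an eleven-membered palladacycle that contracts on reductive elimination, with both reacting carbons inside the new ring. No stereocentre is formed; C6, C7 and C8 are spectators and the C1=C10 geometry is inherited from the triflate. The step needs ring closure to outrun intermolecular coupling, protodeboronation and β-hydride elimination. Slow addition at high dilution serves the first, and the turn elements already in 21 (trans-lactone, cis C4=C5, triflate cis to C9) hold C2 near C1.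

Step 14
Reactants: 23 macrocyclic lactone ester
Product: 25 (3aS,4R,6E,10E,11aR)-4-(TBSO)-10-[(TBDPSO)methyl]-6-(hydroxymethyl)-3a,4,5,8,9,11a-hexahydrocyclodeca[b]furan-2(3H)-one, via silyl ketene acetal 24 (not isolated)
Conditions: LiN(SiMe3)2 (1.1 equiv), THF, −78 °C, then Me3SiCl; i-Bu2AlH (3 equiv), −78 → −40 °C; aq. KNaC4H4O6, then 1 M HCl wash
Reagents that add atoms: none
Why: The lactone is again masked as its silyl ketene acetal (the enoate has no α-hydrogen), so the aluminium hydride performs only the 1,2-reduction of the conjugated C14 ester to the allylic alcohol; work-up returns the lactone.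

Step 15
Reactants: 25 lactone alcohol; 26 N,N-dimethylmethaniminium iodide
Product: 29 (3aS,4R,6E,10E,11aR)-4-(TBSO)-10-[(TBDPSO)methyl]-6-(hydroxymethyl)-3-methylidene-3a,4,5,8,9,11a-hexahydrocyclodeca[b]furan-2(3H)-one, via Mannich base 27 (not isolated), via ammonium iodide 28 (not isolated)
Conditions: LiN(i-Pr)2 (2.3 equiv), THF, −78 °C; 26 (3 equiv), −78 °C → rt; MeI, MeOH, rt; aq. NaHCO3, CH2Cl2, rt
Reagents that add atoms: none
Why: Eschenmoser α-methylenation: Mannich reaction of the lactone enolate, N-methylation and base-induced β-elimination. The C14 alkoxide consumes the extra equivalent of base and is returned as the alcohol on work-up.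

Step 16
Reactants: 29 α-methylene lactone
Product: 30 (3aR,4R,6E,10E,11aR)-10-[(TBDPSO)methyl]-4-hydroxy-6-(hydroxymethyl)-3-methylidene-3a,4,5,8,9,11a-hexahydrocyclodeca[b]furan-2(3H)-one
Conditions: HF (48 % aq.), MeCN, 0 °C
Reagents that add atoms: none
Why: Acidic desilylation removes the secondary TBS ether while the much more acid-stable TBDPS ether should stay; base is avoided so that the lactone does not migrate to O8.

Step 17
Reactants: 30 diol
Product: 31 (3aR,4R,6E,10E,11aR)-10-[(TBDPSO)methyl]-4-hydroxy-3-methylidene-6-[(TESO)methyl]-3a,4,5,8,9,11a-hexahydrocyclodeca[b]furan-2(3H)-one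
Conditions: Et3SiCl (1.05 equiv), imidazole, CH2Cl2, −78 → −40 °C
Reagents that add atoms: chlorotriethylsilane, CC[Si](Cl)(CC)CC
Why: Selective silylation of the primary allylic C14 alcohol over the hindered secondary C8 alcohol.

Step 18
Reactants: 31 C8 alcohol; 32 (2S)-2-methylbutanoic acid
Product: 33 (3aR,4R,6E,10E,11aR)-10-[(TBDPSO)methyl]-3-methylidene-2-oxo-6-[(TESO)methyl]-2,3,3a,4,5,8,9,11a-octahydrocyclodeca[b]furan-4-yl (2S)-2-methylbutanoate
Conditions: N,N′-dicyclohexylcarbodiimide, 4-(dimethylamino)pyridine (cat.), CH2Cl2, 0 °C → rt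
Reagents that add atoms: none
Why: Steglich esterification; C14 is still a silyl ether, so O8 cannot be lost to a hemiacetal, and the mild conditions should keep the α-centre of the acid.

Step 19
Reactants: 33 ester
Product: 34 (3aR,4R,6E,10E,11aR)-10-[(TBDPSO)methyl]-6-formyl-3-methylidene-2-oxo-2,3,3a,4,5,8,9,11a-octahydrocyclodeca[b]furan-4-yl (2S)-2-methylbutanoate
Conditions: (COCl)2, Me2SO, CH2Cl2, −78 → −30 °C; Et3N, −78 → 0 °C
Reagents that add atoms: none
Why: Under Swern conditions a primary triethylsilyl ether is attacked by the chlorosulfonium salt and oxidised directly to the aldehyde (oxidative desilylation); the TBDPS ether, the ester and the α-methylene lactone should not react.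

Step 20
Reactants: 34 enal
Product: 35 (3aR,4R,6E,10E,11aR)-6-formyl-10-(hydroxymethyl)-3-methylidene-2-oxo-2,3,3a,4,5,8,9,11a-octahydrocyclodeca[b]furan-4-yl (2S)-2-methylbutanoate
Conditions: HF·pyridine, pyridine, THF, 0 °C → rt
Reagents that add atoms: none
Why: Buffered fluoride desilylation of the primary allylic TBDPS ether; neither Michael acceptor nor the ester is exposed to base.

## Compound list

1 | but-2-yne-1,4-diol | OCC#CCO | starting material
2 | 4-(TBDPSO)but-2-yn-1-ol | OCC#CCO[Si](c1ccccc1)(c1ccccc1)C(C)(C)C | intermediate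
3 | (2Z)-4-(TBDPSO)-3-iodobut-2-en-1-ol | OC/C=C(/CO[Si](c1ccccc1)(c1ccccc1)C(C)(C)C)I | intermediate
4 | tributyl(ethenyl)stannane | C=C[Sn](CCCC)(CCCC)CCCC | starting material
5 | (2E)-3-[(TBDPSO)methyl]penta-2,4-dien-1-ol (CH2OH cis to vinyl) | OC/C=C(/CO[Si](c1ccccc1)(c1ccccc1)C(C)(C)C)C=C | intermediate
6 | (2E)-3-[(TBDPSO)methyl]penta-2,4-dienal (CHO cis to vinyl) | O=C/C=C(/CO[Si](c1ccccc1)(c1ccccc1)C(C)(C)C)C=C | intermediate
7 | (4S)-4-benzyl-1,3-oxazolidin-2-one | O=C1N[C@@H](Cc2ccccc2)CO1 | starting material
8 | methyl 4-chloro-4-oxobutanoate | COC(=O)CCC(=O)Cl | starting material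
9 | methyl 4-[(4S)-4-benzyl-2-oxo-1,3-oxazolidin-3-yl]-4-oxobutanoate | COC(=O)CCC(=O)N1[C@@H](Cc2ccccc2)COC1=O | intermediate
10 | methyl (3S,4R,5E)-3-{[(4S)-4-benzyl-2-oxo-1,3-oxazolidin-3-yl]carbonyl}-6-[(TBDPSO)methyl]-4-hydroxyocta-5,7-dienoate | COC(=O)C[C@@H]([C@H](O)/C=C(/CO[Si](c1ccccc1)(c1ccccc1)C(C)(C)C)C=C)C(=O)N1[C@@H](Cc2ccccc2)COC1=O | intermediate
11 | (4S)-4-benzyl-3-{[(2R,3S)-2-{(1E)-2-[(TBDPSO)methyl]buta-1,3-dien-1-yl}-5-oxooxolan-3-yl]carbonyl}-1,3-oxazolidin-2-one | C1C(=O)O[C@H](/C=C(/CO[Si](c2ccccc2)(c2ccccc2)C(C)(C)C)C=C)[C@H]1C(=O)N1[C@@H](Cc2ccccc2)COC1=O | intermediate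
12 | S-ethyl (2R,3S)-2-{(1E)-2-[(TBDPSO)methyl]buta-1,3-dien-1-yl}-5-oxooxolane-3-carbothioate | C1C(=O)O[C@H](/C=C(/CO[Si](c2ccccc2)(c2ccccc2)C(C)(C)C)C=C)[C@H]1C(=O)SCC | intermediate
13 | methyl 3-iodopropanoate | COC(=O)CCI | starting material
14 | iodo(3-methoxy-3-oxopropyl)zinc | COC(=O)CC[Zn]I | intermediate
15 | methyl 4-[(2R,3S)-2-{(1E)-2-[(TBDPSO)methyl]buta-1,3-dien-1-yl}-5-oxooxolan-3-yl]-4-oxobutanoate | C1C(=O)O[C@H](/C=C(/CO[Si](c2ccccc2)(c2ccccc2)C(C)(C)C)C=C)[C@H]1C(=O)CCC(=O)OC | intermediate
16 | methyl (4R)-4-hydroxy-4-[(2R,3R)-2-{(1E)-2-[(TBDPSO)methyl]buta-1,3-dien-1-yl}-5-oxooxolan-3-yl]butanoate | C1C(=O)O[C@H](/C=C(/CO[Si](c2ccccc2)(c2ccccc2)C(C)(C)C)C=C)[C@H]1[C@H](O)CCC(=O)OC | intermediate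
17 | methyl (4R)-4-(TBSO)-4-[(2R,3S)-2-{(1E)-2-[(TBDPSO)methyl]buta-1,3-dien-1-yl}-5-oxooxolan-3-yl]butanoate | C1C(=O)O[C@H](/C=C(/CO[Si](c2ccccc2)(c2ccccc2)C(C)(C)C)C=C)[C@H]1[C@H](O[Si](C)(C)C(C)(C)C)CCC(=O)OC | intermediate
18 | ethyl formate | CCOC=O | starting material
19 | methyl (4R)-4-(TBSO)-4-[(2R,3S)-2-{(1E)-2-[(TBDPSO)methyl]buta-1,3-dien-1-yl}-5-[(trimethylsilyl)oxy]-2,3-dihydrofuran-3-yl]butanoate | C1=C(O[Si](C)(C)C)O[C@H](/C=C(/CO[Si](c2ccccc2)(c2ccccc2)C(C)(C)C)C=C)[C@H]1[C@H](O[Si](C)(C)C(C)(C)C)CCC(=O)OC | intermediate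
20 | methyl (2Z,4R)-4-(TBSO)-2-(hydroxymethylidene)-4-[(2R,3S)-2-{(1E)-2-[(TBDPSO)methyl]buta-1,3-dien-1-yl}-5-oxooxolan-3-yl]butanoate (enol of the 2-formyl ester) | C1C(=O)O[C@H](/C=C(/CO[Si](c2ccccc2)(c2ccccc2)C(C)(C)C)C=C)[C@H]1[C@H](O[Si](C)(C)C(C)(C)C)C/C(C(=O)OC)=C/O | intermediate
21 | methyl (2E,4R)-4-(TBSO)-4-[(2R,3S)-2-{(1E)-2-[(TBDPSO)methyl]buta-1,3-dien-1-yl}-5-oxooxolan-3-yl]-2-({[(trifluoromethyl)sulfonyl]oxy}methylidene)butanoate | C1C(=O)O[C@H](/C=C(/CO[Si](c2ccccc2)(c2ccccc2)C(C)(C)C)C=C)[C@H]1[C@H](O[Si](C)(C)C(C)(C)C)C/C(C(=O)OC)=C\OS(=O)(=O)C(F)(F)F | intermediate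
22 | methyl (2E,4R)-4-[(2R,3S)-2-{(1E)-4-(9-borabicyclo[3.3.1]nonan-9-yl)-2-[(TBDPSO)methyl]but-1-en-1-yl}-5-oxooxolan-3-yl]-4-(TBSO)-2-({[(trifluoromethyl)sulfonyl]oxy}methylidene)butanoate | C1C(=O)O[C@H](/C=C(/CO[Si](c2ccccc2)(c2ccccc2)C(C)(C)C)CCB2C3CCCC2CCC3)[C@H]1[C@H](O[Si](C)(C)C(C)(C)C)C/C(C(=O)OC)=C\OS(=O)(=O)C(F)(F)F | intermediate
23 | methyl (3aS,4R,6E,10E,11aR)-4-(TBSO)-10-[(TBDPSO)methyl]-2-oxo-2,3,3a,4,5,8,9,11a-octahydrocyclodeca[b]furan-6-carboxylate | C1C(=O)O[C@@H]2/C=C(/CO[Si](c3ccccc3)(c3ccccc3)C(C)(C)C)CC/C=C(/C(=O)OC)C[C@@H](O[Si](C)(C)C(C)(C)C)[C@@H]12 | intermediate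
24 | methyl (3aS,4R,6E,10E,11aR)-4-(TBSO)-10-[(TBDPSO)methyl]-2-[(trimethylsilyl)oxy]-3a,4,5,8,9,11a-hexahydrocyclodeca[b]furan-6-carboxylate | C1=C(O[Si](C)(C)C)O[C@@H]2/C=C(/CO[Si](c3ccccc3)(c3ccccc3)C(C)(C)C)CC/C=C(/C(=O)OC)C[C@@H](O[Si](C)(C)C(C)(C)C)[C@@H]12 | intermediate
25 | (3aS,4R,6E,10E,11aR)-4-(TBSO)-10-[(TBDPSO)methyl]-6-(hydroxymethyl)-3a,4,5,8,9,11a-hexahydrocyclodeca[b]furan-2(3H)-one | C1C(=O)O[C@@H]2/C=C(/CO[Si](c3ccccc3)(c3ccccc3)C(C)(C)C)CC/C=C(/CO)C[C@@H](O[Si](C)(C)C(C)(C)C)[C@@H]12 | intermediate
26 | N,N-dimethylmethaniminium iodide | C=[N+](C)C.[I-] | starting material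
27 | 3-[(dimethylamino)methyl] derivative of 25 (C11 epimers, centre removed in the same step) | CN(C)CC1C(=O)O[C@@H]2/C=C(/CO[Si](c3ccccc3)(c3ccccc3)C(C)(C)C)CC/C=C(/CO)C[C@@H](O[Si](C)(C)C(C)(C)C)[C@@H]12 | intermediate
28 | trimethylammonium iodide of 27 | C[N+](C)(C)CC1C(=O)O[C@@H]2/C=C(/CO[Si](c3ccccc3)(c3ccccc3)C(C)(C)C)CC/C=C(/CO)C[C@@H](O[Si](C)(C)C(C)(C)C)[C@@H]12.[I-] | intermediate
29 | (3aS,4R,6E,10E,11aR)-4-(TBSO)-10-[(TBDPSO)methyl]-6-(hydroxymethyl)-3-methylidene-3a,4,5,8,9,11a-hexahydrocyclodeca[b]furan-2(3H)-one | C=C1C(=O)O[C@@H]2/C=C(/CO[Si](c3ccccc3)(c3ccccc3)C(C)(C)C)CC/C=C(/CO)C[C@@H](O[Si](C)(C)C(C)(C)C)[C@@H]12 | intermediate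
30 | (3aR,4R,6E,10E,11aR)-10-[(TBDPSO)methyl]-4-hydroxy-6-(hydroxymethyl)-3-methylidene-3a,4,5,8,9,11a-hexahydrocyclodeca[b]furan-2(3H)-one | C=C1C(=O)O[C@@H]2/C=C(/CO[Si](c3ccccc3)(c3ccccc3)C(C)(C)C)CC/C=C(/CO)C[C@@H](O)[C@@H]12 | intermediate
31 | (3aR,4R,6E,10E,11aR)-10-[(TBDPSO)methyl]-4-hydroxy-3-methylidene-6-[(TESO)methyl]-3a,4,5,8,9,11a-hexahydrocyclodeca[b]furan-2(3H)-one | C=C1C(=O)O[C@@H]2/C=C(/CO[Si](c3ccccc3)(c3ccccc3)C(C)(C)C)CC/C=C(/CO[Si](CC)(CC)CC)C[C@@H](O)[C@@H]12 | intermediate
32 | (2S)-2-methylbutanoic acid | CC[C@H](C)C(=O)O | starting material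
33 | (3aR,4R,6E,10E,11aR)-10-[(TBDPSO)methyl]-3-methylidene-2-oxo-6-[(TESO)methyl]-2,3,3a,4,5,8,9,11a-octahydrocyclodeca[b]furan-4-yl (2S)-2-methylbutanoate | C=C1C(=O)O[C@@H]2/C=C(/CO[Si](c3ccccc3)(c3ccccc3)C(C)(C)C)CC/C=C(/CO[Si](CC)(CC)CC)C[C@@H](OC(=O)[C@@H](C)CC)[C@@H]12 | intermediate
34 | (3aR,4R,6E,10E,11aR)-10-[(TBDPSO)methyl]-6-formyl-3-methylidene-2-oxo-2,3,3a,4,5,8,9,11a-octahydrocyclodeca[b]furan-4-yl (2S)-2-methylbutanoate | C=C1C(=O)O[C@@H]2/C=C(/CO[Si](c3ccccc3)(c3ccccc3)C(C)(C)C)CC/C=C(/C=O)C[C@@H](OC(=O)[C@@H](C)CC)[C@@H]12 | intermediate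
35 | (3aR,4R,6E,10E,11aR)-6-formyl-10-(hydroxymethyl)-3-methylidene-2-oxo-2,3,3a,4,5,8,9,11a-octahydrocyclodeca[b]furan-4-yl (2S)-2-methylbutanoate | C=C1C(=O)O[C@@H]2/C=C(/CO)CC/C=C(/C=O)C[C@@H](OC(=O)[C@@H](C)CC)[C@@H]12 | target

## Step count and least certain steps

Total: 20 steps. Longest linear sequence: 19 steps (steps 1–4 and 6–20; step 5 is a one-step branch).

**Step 13 (key step).** The likely failure is intermolecular coupling outrunning ring closure, or slow transmetalation that lets the borane protodeboronate and the alkylpalladium undergo β-hydride elimination. Zerovalent palladium may also ionise the allylic C6–O bond of the lactone. The cause is that a ten-membered ring is the least favourable size for this coupling in both entropy and strain. Fallback, keeping the C1–C2 bond but changing the nucleophile to zinc: starting from 21, hydroboration as in step 13 followed by buffered H2O2 (NaOAc) gives the C2 primary alcohol F1. PPh3, I2 and imidazole convert it into the C2 iodide F2, and zinc insertion (Zn, LiCl, THF) gives the alkylzinc iodide F3. Intramolecular Negishi coupling (Pd2(dba)3, 2-dicyclohexylphosphino-2′,6′-dimethoxybiphenyl, THF, high dilution) then returns to 23.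

**Step 11.** Site selectivity may be lost, with formylation at C11, if silylation of the lactone enolate is incomplete or if ethoxide cleaves the silyl ketene acetal. An unmasked lactone could also suffer Claisen attack by the C10 enolate. Fallback, bringing C1 in at the alcohol level with the zinc reagent so that no enolate is needed: commercial methyl 2-(hydroxymethyl)prop-2-enoate is hydroiodinated (NaI, Me3SiCl, MeCN, then water) to methyl 3-hydroxy-2-(iodomethyl)propanoate F4 and silylated (Et3SiCl, imidazole) to methyl 3-iodo-2-[(TESO)methyl]propanoate F5. Its zinc reagent F6 is coupled with 12 under the conditions of step 8 to the ketone F7 (both C10 epimers, which converge later). Reduction as in step 9 gives the alcohol F8 and silylation as in step 10 the bis-silyl ether F9. Swern oxidation of the primary triethylsilyl ether, as in step 19, then gives 20.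

**Step 12.** The geometric selectivity may erode if the enolate reacts as a chelated or tight ion pair, which puts the triflate cis to the ester; that isomer cannot close to the ring-cis alkene. Fallback, changing the leaving group and the way the geometry is set: from 20, TsCl with N-methylimidazole and Et3N (a metal-free sulfonylation that favours oxygen anti to the ester) gives the (E)-enol tosylate F10. Hydroboration as in step 13 gives its alkylborane F11, and coupling with Pd(OAc)2, 2-dicyclohexylphosphino-2′,6′-dimethoxybiphenyl and K3PO4 under dilution returns to 23.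

**Step 9.** Facial selectivity may be poor because both α-branches of the ketone are ring bonds, and the new alkoxide may lactonise onto C14 if the quench is not cold. Fallback, replacing substrate control by catalyst control: 15 is reduced with catecholborane and the S enantiomer of 1-methyl-3,3-diphenyltetrahydro-1H,3H-pyrrolo[1,2-c][1,3,2]oxazaborole. By the large/small model (C7 large, C9 small) this should give 16 with the 8R carbinol and makes no new compound.

**Step 6.** Dienal 6 may isomerise about C4=C5 or undergo reversible oxa-6π ring closure in the presence of the ammonium triflate, which would erode the alkene geometry carried into the lactone. Fallback, carrying iodine through the aldol and adding the vinyl group afterwards: 3 is oxidised (MnO2) to (2Z)-4-(TBDPSO)-3-iodobut-2-enal F12. Aldol reaction with the boron enolate of 9 as in step 6 gives the iodo aldol adduct F13, which lactonises to the iodo lactone imide F14. Stille coupling with 4 under the conditions of step 3 returns to 11.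

## Further compounds

F1 | step 13 | methyl (2E,4R)-4-(TBSO)-4-[(2R,3S)-2-{(1E)-4-hydroxy-2-[(TBDPSO)methyl]but-1-en-1-yl}-5-oxooxolan-3-yl]-2-({[(trifluoromethyl)sulfonyl]oxy}methylidene)butanoate | C1C(=O)O[C@H](/C=C(/CO[Si](c2ccccc2)(c2ccccc2)C(C)(C)C)CCO)[C@H]1[C@H](O[Si](C)(C)C(C)(C)C)C/C(C(=O)OC)=C\OS(=O)(=O)C(F)(F)F
F2 | step 13 | C2 iodide corresponding to F1 | C1C(=O)O[C@H](/C=C(/CO[Si](c2ccccc2)(c2ccccc2)C(C)(C)C)CCI)[C@H]1[C@H](O[Si](C)(C)C(C)(C)C)C/C(C(=O)OC)=C\OS(=O)(=O)C(F)(F)F
F3 | step 13 | alkylzinc iodide from F2 | C1C(=O)O[C@H](/C=C(/CO[Si](c2ccccc2)(c2ccccc2)C(C)(C)C)CC[Zn]I)[C@H]1[C@H](O[Si](C)(C)C(C)(C)C)C/C(C(=O)OC)=C\OS(=O)(=O)C(F)(F)F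
F4 | step 11 | methyl 3-hydroxy-2-(iodomethyl)propanoate (racemic) | COC(=O)C(CO)CI
F5 | step 11 | methyl 3-iodo-2-[(TESO)methyl]propanoate (racemic) | COC(=O)C(CI)CO[Si](CC)(CC)CC
F6 | step 11 | iodo{3-methoxy-3-oxo-2-[(TESO)methyl]propyl}zinc | COC(=O)C(C[Zn]I)CO[Si](CC)(CC)CC
F7 | step 11 | methyl 4-[(2R,3S)-2-{(1E)-2-[(TBDPSO)methyl]buta-1,3-dien-1-yl}-5-oxooxolan-3-yl]-4-oxo-2-[(TESO)methyl]butanoate (C10 epimers) | C1C(=O)O[C@H](/C=C(/CO[Si](c2ccccc2)(c2ccccc2)C(C)(C)C)C=C)[C@H]1C(=O)CC(CO[Si](CC)(CC)CC)C(=O)OC
F8 | step 11 | methyl (4R)-4-hydroxy-4-[(2R,3R)-2-{(1E)-2-[(TBDPSO)methyl]buta-1,3-dien-1-yl}-5-oxooxolan-3-yl]-2-[(TESO)methyl]butanoate (C10 epimers) | C1C(=O)O[C@H](/C=C(/CO[Si](c2ccccc2)(c2ccccc2)C(C)(C)C)C=C)[C@H]1[C@H](O)CC(CO[Si](CC)(CC)CC)C(=O)OC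
F9 | step 11 | methyl (4R)-4-(TBSO)-4-[(2R,3S)-2-{(1E)-2-[(TBDPSO)methyl]buta-1,3-dien-1-yl}-5-oxooxolan-3-yl]-2-[(TESO)methyl]butanoate (C10 epimers) | C1C(=O)O[C@H](/C=C(/CO[Si](c2ccccc2)(c2ccccc2)C(C)(C)C)C=C)[C@H]1[C@H](O[Si](C)(C)C(C)(C)C)CC(CO[Si](CC)(CC)CC)C(=O)OC
F10 | step 12 | methyl (2E,4R)-4-(TBSO)-4-[(2R,3S)-2-{(1E)-2-[(TBDPSO)methyl]buta-1,3-dien-1-yl}-5-oxooxolan-3-yl]-2-({[(4-methylphenyl)sulfonyl]oxy}methylidene)butanoate | C1C(=O)O[C@H](/C=C(/CO[Si](c2ccccc2)(c2ccccc2)C(C)(C)C)C=C)[C@H]1[C@H](O[Si](C)(C)C(C)(C)C)C/C(C(=O)OC)=C\OS(=O)(=O)c1ccc(C)cc1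
F11 | step 12 | B-alkyl-9-borabicyclo[3.3.1]nonane from F10 (boron on C2) | C1C(=O)O[C@H](/C=C(/CO[Si](c2ccccc2)(c2ccccc2)C(C)(C)C)CCB2C3CCCC2CCC3)[C@H]1[C@H](O[Si](C)(C)C(C)(C)C)C/C(C(=O)OC)=C\OS(=O)(=O)c1ccc(C)cc1
F0 | step 9 | none | none
F12 | step 6 | (2Z)-4-(TBDPSO)-3-iodobut-2-enal | O=C/C=C(/CO[Si](c1ccccc1)(c1ccccc1)C(C)(C)C)I
F13 | step 6 | methyl (3S,4S,5Z)-3-{[(4S)-4-benzyl-2-oxo-1,3-oxazolidin-3-yl]carbonyl}-7-(TBDPSO)-4-hydroxy-6-iodohept-5-enoate | COC(=O)C[C@@H]([C@H](O)/C=C(/CO[Si](c1ccccc1)(c1ccccc1)C(C)(C)C)I)C(=O)N1[C@@H](Cc2ccccc2)COC1=O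
F14 | step 6 | (4S)-4-benzyl-3-{[(2S,3S)-2-[(1Z)-3-(TBDPSO)-2-iodoprop-1-en-1-yl]-5-oxooxolan-3-yl]carbonyl}-1,3-oxazolidin-2-one | C1C(=O)O[C@H](/C=C(/CO[Si](c2ccccc2)(c2ccccc2)C(C)(C)C)I)[C@H]1C(=O)N1[C@@H](Cc2ccccc2)COC1=O
A1 | alternative 1 | trans-fused ten-membered γ-lactone, C11 unsubstituted, C14 p-methoxybenzyl ether, C8 triethylsilyl ether, C15 TBDPS ether | C1C(=O)O[C@@H]2/C=C(/CO[Si](c3ccccc3)(c3ccccc3)C(C)(C)C)CC/C=C(/COCc3ccc(OC)cc3)C[C@@H](O[Si](CC)(CC)CC)[C@@H]12
A2 | alternative 2 | ten-membered C10 enol triflate with ring-cis C4=C5, C6 TBS ether, C8 p-methoxybenzyl ether and a 3-(TBSO)prop-1-en-2-yl group on C7 | CC(C)(C)[Si](C)(C)O[C@@H]1/C=C(/CO[Si](c2ccccc2)(c2ccccc2)C(C)(C)C)CC/C=C(\OS(=O)(=O)C(F)(F)F)C[C@@H](OCc2ccc(OC)cc2)[C@H]1C(=C)CO[Si](C)(C)C(C)(C)C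
A3 | alternative 3 | 8-hydroxy germacranolide with C14 p-methoxybenzyl ether and C15 TBDPS ether | C=C1C(=O)O[C@@H]2/C=C(/CO[Si](c3ccccc3)(c3ccccc3)C(C)(C)C)CC/C=C(/COCc3ccc(OC)cc3)C[C@@H](O)[C@@H]12
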